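## Analysis of the target

Target 21 (C28H24O4) is a 20-membered cyclophane of four benzene rings joined in the order A–O–B–CH2CH2–C–O–D–CH2CH2–A. It is therefore two bibenzyl units tied together by two diaryl ether oxygens. Ring A carries a hydroxyl, the ether oxygen to ring B ortho to that hydroxyl, and its CH2 para to the ether oxygen. Ring D carries the ether oxygen to ring C, a hydroxyl ortho to it, and its CH2 para to the hydroxyl. Ring B is 1,3-linked (O and CH2) and ring C is 1,4-linked (O and CH2). The molecule has no stereocentre and no double bond, and the large flexible ring is not expected to show isolable planar chirality. The sensitive groups are the two phenols, each a catechol mono-aryl ether that oxidises easily; both are best carried as methyl ethers until the last step. The diaryl ethers and benzylic CH2 groups are robust. The difficulty is the entropically unfavourable closure of an unbiased 20-membered ring without leaving extra substituents on rings B and C, which carry no handle. The strategy rests on ring C: it bears only the oxygen to ring D and the bridge carbon to ring B, para to each other. A 4-aryloxy-2-pyranone supplies four ring carbons with the oxygen already on C4. A terminal ynone supplies the other two, its carbonyl being the future bridge carbon. Loss of the lactone bridge leaves exactly the para pattern, so ring C can be made, and its formation can serve as the ring closure.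

## Retrosynthetic reasoning

**21 to 20.** The two O–CH3 bonds are cut last. Methyl ethers are the smallest protection that survives base, hydride, organometallic, oxidative and thermal steps, and both come with purchased building blocks. The forward reaction must cleave two aryl methyl ethers without touching the diaryl ethers, which a boron trihalide does.

**20 to 18.** The CH2 next to ring C is traced back to a carbonyl in macrocyclic ketone 18. The carbonyl is placed there because that carbon must be the activating acyl group of the dienophile in the ring-forming step. The forward reaction is a deoxygenation of an aryl ketone whose para aryloxy group stabilises the benzylic cation.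

**18 to 16 (through 17).** Two C–C bonds of ring C are cut: the bond from the acyl-bearing carbon to one ortho carbon, and the bond from the other ortho carbon to its meta neighbour. This opens ring C and the macrocycle together and leads to pyranone ynone 16. Cutting here turns the ring closure into a cycloaddition followed by an irreversible aromatisation, with no separate macrocyclisation step and no leftover functional group on ring C. The forward reaction must pair C3 of the pyranone with the terminal alkyne carbon and C6 with the acyl-bearing carbon, then expel the lactone bridge of 17 by decarboxylation.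

**16 to 15.** The ynone is traced back to propargylic alcohol 15. An ynone cannot be present while a phenoxide is in the flask, because the phenoxide would add to it. A pyranone cannot be present while an ester is converted with organometallic reagents. The ynone is therefore unmasked by a neutral oxidation only after the pyranone is in place.

**15 to 12 and 14.** The bond between C4 of the pyranone and the ring D oxygen is cut, giving phenol 12 and 4-bromopyranone 14, which comes from 4-hydroxypyranone 13. A bromide is chosen over a sulfonate ester because a sulfonate of this vinylogous acid offers the phenoxide a second electrophilic site at sulfur. The bromide can only be displaced at carbon. The forward reaction must let the phenoxide react in the presence of the secondary alcohol of 12, which the difference in acidity allows.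

**12 to 11 to 10.** The bond between the carbinol carbon and the alkyne is cut, giving aldehyde 11, which comes from ester 10 by partial reduction. The two-carbon arylacetic chain of ring B thus supplies the benzylic CH2 and the future carbonyl carbon. The alkyne enters only after the hydrogenation step, which it would not survive.

**10 to 9 to 3 and 7.** The central bond of the A–D bibenzyl is cut as a stilbene double bond, giving aldehyde 3 and phosphonium salt 7, which reacts through ylide 8. The olefination joins the two halves under mild base. The hydrogenation that saturates stilbene 9 also removes the benzyl group and frees the ring D phenol exactly when it is needed.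

**7 to 5 to 4.** The phosphonium salt comes from benzylic alcohol 5, through bromide 6, and so from aldehyde 4. Compound 4 already holds the ring D oxygen pattern, with the oxygen that will bind ring C masked as a benzyl ether.

**3 to 1 and 2.** The diaryl ether C–O bond on ring A is cut. The fluoride of 2 is para to the aldehyde and can be displaced by the phenoxide of 1. This sets the A–O–B ether and the ring A substitution pattern in one step from two purchased compounds.

## Alternatives that were turned down

**Alternative 1:** The ring B carbon–oxygen bond would be cut. The open-chain precursor A2 carries a free ring A phenol and a symmetric 2-(trimethylsilyl)-1,3-bis(triflyloxy) ring B. Fluoride (CsF) would release an aryne, the phenoxide would add to the aryne carbon remote from the remaining triflate, and protonation would give macrocyclic aryl triflate A1.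
- For it: the ring closure is ionic, runs near room temperature and uses a very reactive electrophile. The symmetric precursor can give only one aryne, and the remaining triflate steers the addition. All four rings are bought. On reaction temperature and intrinsic rate of bond formation it is stronger than the chosen route.
- Against it: ring B of the target has no third substituent, so the triflate of A1 is a placeholder. It must be removed by a further reduction (for example Pd(OAc)2, PPh3, HCO2H, Et3N) before A1 would join the chosen route at 20. The ring B unit of A2 needs its own multi-step preparation. After the addition the aryl anion sits ortho to the second triflate, where loss of triflate to a second aryne or triflyl migration competes with protonation. The aryne is short-lived, so at high dilution capture by fluoride, solvent or the anisole rings competes with capture across 20 atoms.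
- Comparison: in the chosen route both partners are stable until heated, and ring C forms with exactly its two substituents, so nothing has to be installed and removed.

**Alternative 2:** The ring D carbon–oxygen bond would be cut. In the open-chain bis(phenol) A4, Tl(NO3)3 in methanol would oxidise the 2,6-dibromophenol of ring D. The oxygen of the 2,6-dichlorophenol of ring C would attack the bromine-bearing ortho carbon, and reduction with Zn would rearomatise with loss of bromide to give trihalogenated macrocycle A3.
- For it: it follows the likely biogenesis. The halogens distinguish the two phenols and block carbon–carbon coupling. The hydroxyl ortho to the new ether on ring D arises directly. As a reaction class for closing macrocyclic diaryl ethers it is at least as well founded as a pyranone cycloaddition across so large a ring.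
- Against it: four halogens must be introduced and three removed from A3 by hydrogenolysis before the ring A methyl ether is cleaved. Ring C needs a hydroxyl-free, halogen-free pattern that the method delivers only after that clean-up. Trivalent thallium is used in stoichiometric amount. The oxidised ring can be captured by methanol or by a second molecule, and the electron-rich ring A is exposed to the oxidant.
- Comparison: the number of steps after ring closure is about the same. The chosen route offers no toxic heavy-metal oxidant, no halogen placeholders and no oxidation of free electron-rich phenols.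

**Alternative 3:** The ring A carbon–oxygen bond would be cut. In the open-chain fluoronitroarene A6, K2CO3 in DMF at high dilution would let the ring B phenoxide displace the fluoride ortho to the nitro group, giving nitro macrocycle A5.
- For it: this is the most dependable ring closure of the four. The nitro-activated addition–elimination runs under mild conditions, is largely indifferent to ring size and gives one constitution. On certainty of the macrocyclisation it is clearly stronger than the chosen route.
- Against it: the nitro group of A5 sits where the ring A hydroxyl belongs. Turning it into a hydroxyl takes reduction, diazotisation and hydrolysis. The last of these is the weakest, because an aryl cation or radical next to a diaryl ether can cyclise onto ring B, be reduced, or couple with the electron-rich rings. A nitro group in A6 also rules out catalytic hydrogenation of a stilbene, so the bibenzyl bridges need a different reduction.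
- Comparison: Alternative 3 places its risk in a poor step after ring closure, on the most valuable material. The chosen route concentrates its risk in the ring closure and follows it with two clean steps.

Key step: step 11

Remark on the chemistry: compounds 12, 15 and 19 have one stereocentre each and, like bridged lactone 17, are racemic; stilbene 9 is an E/Z mixture. All these elements are removed later, so none is controlled.

## Route

Step 1
Reactants: 1 methyl 2-(3-hydroxyphenyl)acetate; 2 4-fluoro-3-methoxybenzaldehyde
Product: 3 methyl 2-[3-(4-formyl-2-methoxyphenoxy)phenyl]acetate
Conditions: K2CO3, DMF, 100 °C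
Reagents that add atoms: none
Why: Nucleophilic aromatic substitution: the para formyl group stabilises the Meisenheimer adduct and fluoride leaves. Carbonate deprotonates the phenol but not the arylacetate CH2, so the ester should pass unchanged under dry conditions.

Step 2
Reactants: 4 3-(benzyloxy)-4-methoxybenzaldehyde
Product: 5 [3-(benzyloxy)-4-methoxyphenyl]methanol
Conditions: NaBH4, MeOH, 0 °C
Reagents that add atoms: none
Why: Borohydride reduction of an aromatic aldehyde; the two ethers are inert.

Step 3
Reactants: 5 [3-(benzyloxy)-4-methoxyphenyl]methanol
Product: 7 {[3-(benzyloxy)-4-methoxyphenyl]methyl}triphenylphosphonium bromide, via benzylic bromide 6 (not isolated)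
Conditions: PPh3·HBr, MeCN, reflux
Reagents that add atoms: triphenylphosphine hydrobromide, Br.c1ccc(cc1)P(c1ccccc1)c1ccccc1
Why: The electron-rich benzylic alcohol is converted by HBr into bromide 6, which the liberated phosphine quaternises at once. This makes the Wittig salt in one operation; the benzyl aryl ether tolerates these conditions.

Step 4
Reactants: 3 methyl 2-[3-(4-formyl-2-methoxyphenoxy)phenyl]acetate; 7 {[3-(benzyloxy)-4-methoxyphenyl]methyl}triphenylphosphonium bromide
Product: 9 methyl 2-[3-[4-[2-[3-(benzyloxy)-4-methoxyphenyl]ethenyl]-2-methoxyphenoxy]phenyl]acetate (E/Z mixture), via phosphorus ylide 8 (not isolated)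
Conditions: K2CO3, 18-crown-6 (cat.), CH2Cl2, reflux
Reagents that add atoms: none
Why: Wittig reaction of a semi-stabilised benzylic ylide generated under solid–liquid phase transfer. The base is too weak to enolise the ester, and the alkene geometry does not matter because the double bond is hydrogenated next.

Step 5
Reactants: 9 methyl 2-[3-[4-[2-[3-(benzyloxy)-4-methoxyphenyl]ethenyl]-2-methoxyphenoxy]phenyl]acetate
Product: 10 methyl 2-[3-[4-[2-(3-hydroxy-4-methoxyphenyl)ethyl]-2-methoxyphenoxy]phenyl]acetate
Conditions: H2 (1 atm), 10% Pd/C, EtOAc–MeOH, rt
Reagents that add atoms: none
Why: Catalytic hydrogenation saturates the stilbene and hydrogenolyses the benzyl ether in the same operation, freeing the ring D phenol. Ester, methyl ethers and diaryl ether are untouched.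

Step 6
Reactants: 10 methyl 2-[3-[4-[2-(3-hydroxy-4-methoxyphenyl)ethyl]-2-methoxyphenoxy]phenyl]acetate
Product: 11 2-[3-[4-[2-(3-hydroxy-4-methoxyphenyl)ethyl]-2-methoxyphenoxy]phenyl]acetaldehyde
Conditions: iBu2AlH (2.3 equiv), CH2Cl2, −78 °C; then aq. potassium sodium tartrate
Reagents that add atoms: none
Why: Partial reduction of an ester: the first equivalent is consumed by the phenol, and the second gives a tetrahedral aluminium hemiacetal that is stable at −78 °C and releases the aldehyde only on work-up. The aldehyde is used crude.

Step 7
Reactants: 11 2-[3-[4-[2-(3-hydroxy-4-methoxyphenyl)ethyl]-2-methoxyphenoxy]phenyl]acetaldehyde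
Product: 12 1-[3-[4-[2-(3-hydroxy-4-methoxyphenyl)ethyl]-2-methoxyphenoxy]phenyl]but-3-yn-2-ol (racemic)
Conditions: HC≡CMgBr (3.5 equiv), THF, 0 °C → rt; then aq. NH4Cl
Reagents that add atoms: ethynylmagnesium bromide, C#C[Mg]Br
Why: Grignard 1,2-addition of a weakly basic acetylide to the aldehyde after the phenol has taken up one equivalent. The new carbinol centre forms without control and is erased by the oxidation in step 10.

Step 8
Reactants: 13 4-hydroxy-2H-pyran-2-one
Product: 14 4-bromo-2H-pyran-2-one
Conditions: Bu4NBr, P2O5, toluene, 100 °C
Reagents that add atoms: tetrabutylammonium bromide, CCCC[N+](CCCC)(CCCC)CCCC.[Br-]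
Why: Deoxybromination of a vinylogous acid: O-phosphorylation makes the C4 oxygen a leaving group and bromide replaces it by addition–elimination. The medium is acidic and non-nucleophilic, so the lactone should survive.

Step 9
Reactants: 12 1-[3-[4-[2-(3-hydroxy-4-methoxyphenyl)ethyl]-2-methoxyphenoxy]phenyl]but-3-yn-2-ol; 14 4-bromo-2H-pyran-2-one
Product: 15 4-[5-[2-[4-[3-(2-hydroxybut-3-yn-1-yl)phenoxy]-3-methoxyphenyl]ethyl]-2-methoxyphenoxy]-2H-pyran-2-one (racemic)
Conditions: K2CO3, MeCN, rt → 40 °C
Reagents that add atoms: none
Why: Vinylogous nucleophilic acyl substitution: the phenoxide adds to C4 of the β-bromo enoate and bromide is expelled. Carbonate ionises the phenol but not the secondary alcohol or the alkyne, so only the ring D oxygen reacts.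

Step 10
Reactants: 15 4-[5-[2-[4-[3-(2-hydroxybut-3-yn-1-yl)phenoxy]-3-methoxyphenyl]ethyl]-2-methoxyphenoxy]-2H-pyran-2-one
Product: 16 4-[2-methoxy-5-[2-[3-methoxy-4-[3-(2-oxobut-3-yn-1-yl)phenoxy]phenyl]ethyl]phenoxy]-2H-pyran-2-one
Conditions: Dess–Martin periodinane, CH2Cl2, 0 °C → rt
Reagents that add atoms: none
Why: Dess–Martin oxidation of a secondary propargylic alcohol under neutral, non-nucleophilic conditions that suit both the pyranone and the new ynone. No free phenol remains that the oxidant could attack.

Step 11
Reactants: 16 4-[2-methoxy-5-[2-[3-methoxy-4-[3-(2-oxobut-3-yn-1-yl)phenoxy]phenyl]ethyl]phenoxy]-2H-pyran-2-one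
Product: 18 macrocyclic aryl benzyl ketone (20-membered ring of the target with both phenols as methyl ethers and C=O on the bridge carbon bound to ring C), via bridged lactone 17 (not isolated)
Conditions: 1,2-dichlorobenzene (0.001 M, syringe-pump addition of 16), BHT (cat.), 180 °C, Ar
Reagents that add atoms: none
Why: On heating, the donor-substituted diene C3=C4–C5=C6 of the 4-aryloxy-2-pyranone and the electron-poor ynone combine in a normal-demand intramolecular [4+2] cycloaddition; C3, the nucleophilic terminus (β to the aryloxy group and reinforced through the diene by the ring oxygen), bonds to the terminal alkyne carbon and C6 bonds to the acyl-bearing carbon. The resulting 2-oxabicyclo[2.2.2]octadienone 17 loses CO2 by a retro-[4+2] fragmentation that is irreversible and driven by aromatisation. The closest known reaction type is the intramolecular 2-pyranone–alkyne Diels–Alder/decarboxylation sequence used to build the benzene ring of cyclophanes. Ring C is closed as a six-membered carbocycle by the cycloaddition itself, four carbons from the pyranone and two from the alkyne, and the 20-membered macrocycle is closed end to end by the same two C–C bonds. The two bridgehead stereocentres of 17 form as a racemate and vanish when CO2 leaves, so no stereocontrol is needed. The step needs para rather than meta orientation and intramolecular rather than intermolecular reaction; the first follows from pairing C3 with the β-carbon of the ynone, a preference the long flexible tether cannot override, and the second from high dilution with slow addition. BHT is there to suppress radical polymerisation of the ynone during the long heating.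

Step 12
Reactants: 18 macrocyclic aryl benzyl ketone
Product: 20 macrocycle dimethyl ether (the target with both hydroxyls as methyl ethers), via benzylic alcohol 19 (not isolated)
Conditions: Et3SiH, CF3CO2H, CH2Cl2, rt → 40 °C
Reagents that add atoms: none
Why: Ionic hydrogenation: the protonated ketone takes hydride from the silane to give alcohol 19, which ionises to a benzylic cation stabilised by the para aryloxy group and takes a second hydride. Any stilbene formed by proton loss is re-protonated to the same cation and converges on 20.

Step 13
Reactants: 20 macrocycle dimethyl ether
Product: 21 the target, 20-membered bis(bibenzyl) diphenol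
Conditions: BBr3, CH2Cl2, −78 °C → rt; then H2O
Reagents that add atoms: none
Why: Lewis-acid cleavage of aryl methyl ethers: boron coordinates the methoxy oxygen and bromide removes the methyl group by SN2. Diaryl ethers have no such alkyl carbon and stay intact.

## Compound list

1 | methyl 2-(3-hydroxyphenyl)acetate | COC(=O)Cc1cccc(O)c1 | starting material
2 | 4-fluoro-3-methoxybenzaldehyde | COc1cc(C=O)ccc1F | starting material
3 | methyl 2-[3-(4-formyl-2-methoxyphenoxy)phenyl]acetate | COC(=O)Cc1cccc(Oc2ccc(C=O)cc2OC)c1 | intermediate
4 | 3-(benzyloxy)-4-methoxybenzaldehyde | COc1ccc(C=O)cc1OCc1ccccc1 | starting material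
5 | [3-(benzyloxy)-4-methoxyphenyl]methanol | COc1ccc(CO)cc1OCc1ccccc1 | intermediate
6 | 2-(benzyloxy)-4-(bromomethyl)-1-methoxybenzene (benzylic bromide, not isolated) | COc1ccc(CBr)cc1OCc1ccccc1 | intermediate
7 | {[3-(benzyloxy)-4-methoxyphenyl]methyl}triphenylphosphonium bromide | COc1ccc(C[P+](c2ccccc2)(c2ccccc2)c2ccccc2)cc1OCc1ccccc1.[Br-] | intermediate
8 | [3-(benzyloxy)-4-methoxybenzylidene]triphenylphosphorane (ylide, not isolated) | COc1ccc(C=P(c2ccccc2)(c2ccccc2)c2ccccc2)cc1OCc1ccccc1 | intermediate
9 | methyl 2-[3-[4-[2-[3-(benzyloxy)-4-methoxyphenyl]ethenyl]-2-methoxyphenoxy]phenyl]acetate (E/Z mixture) | COC(=O)Cc1cccc(Oc2ccc(C=Cc3ccc(OC)c(OCc4ccccc4)c3)cc2OC)c1 | intermediate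
10 | methyl 2-[3-[4-[2-(3-hydroxy-4-methoxyphenyl)ethyl]-2-methoxyphenoxy]phenyl]acetate | COC(=O)Cc1cccc(Oc2ccc(CCc3ccc(OC)c(O)c3)cc2OC)c1 | intermediate
11 | 2-[3-[4-[2-(3-hydroxy-4-methoxyphenyl)ethyl]-2-methoxyphenoxy]phenyl]acetaldehyde | O=CCc1cccc(Oc2ccc(CCc3ccc(OC)c(O)c3)cc2OC)c1 | intermediate
12 | 1-[3-[4-[2-(3-hydroxy-4-methoxyphenyl)ethyl]-2-methoxyphenoxy]phenyl]but-3-yn-2-ol (racemic) | C#CC(O)Cc1cccc(Oc2ccc(CCc3ccc(OC)c(O)c3)cc2OC)c1 | intermediate
13 | 4-hydroxy-2H-pyran-2-one | O=C1C=C(O)C=CO1 | starting material
14 | 4-bromo-2H-pyran-2-one | O=C1C=C(Br)C=CO1 | intermediate
15 | 4-[5-[2-[4-[3-(2-hydroxybut-3-yn-1-yl)phenoxy]-3-methoxyphenyl]ethyl]-2-methoxyphenoxy]-2H-pyran-2-one (racemic) | C#CC(O)Cc1cccc(Oc2ccc(CCc3ccc(OC)c(OC4=CC(=O)OC=C4)c3)cc2OC)c1 | intermediate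
16 | 4-[2-methoxy-5-[2-[3-methoxy-4-[3-(2-oxobut-3-yn-1-yl)phenoxy]phenyl]ethyl]phenoxy]-2H-pyran-2-one (pyranone ynone) | O=C1C=C(Oc2cc(CCc3ccc(Oc4cccc(CC(=O)C#C)c4)c(OC)c3)ccc2OC)C=CO1 | intermediate
17 | bridged lactone: 2-oxabicyclo[2.2.2]octa-5,7-dien-3-one embedded in the macrocycle, ring D aryloxy group on C5, acyl chain to ring B on C7 (racemic, not isolated) | O=C1OC2C=C(Oc3cc4ccc3OC)C1C=C2C(=O)Cc1cccc(c1)Oc1ccc(CC4)cc1OC | intermediate
18 | macrocyclic aryl benzyl ketone, dimethyl ether | COc1cc2ccc1Oc1cccc(c1)CC(=O)c1ccc(cc1)Oc1cc(ccc1OC)CC2 | intermediate
19 | macrocyclic benzylic alcohol, dimethyl ether (racemic, not isolated) | COc1cc2ccc1Oc1cccc(c1)CC(O)c1ccc(cc1)Oc1cc(ccc1OC)CC2 | intermediate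
20 | macrocycle dimethyl ether | COc1cc2ccc1Oc1cccc(c1)CCc1ccc(cc1)Oc1cc(ccc1OC)CC2 | intermediate
21 | target macrocyclic bis(bibenzyl) diphenol | Oc1cc2ccc1Oc1cccc(c1)CCc1ccc(cc1)Oc1cc(ccc1O)CC2 | target

## Step count and least certain steps

Total step count: 13. Longest linear sequence: 11 steps (steps 2, 3, 4, 5, 6, 7, 9, 10, 11, 12 and 13, from 4).

**Step 11 (key step).** At the dilution needed for ring closure the cycloaddition may be too slow. Thermal decay of the ynone and intermolecular cycloaddition to oligomers could then overtake the macrocyclisation, and some meta orientation could leak through because the tether does not enforce the para mode.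
- Fallback, from 10 back to 18: ring C is brought in intact and the macrocycle is closed at the ring D oxygen. Ester 10 is converted with MeNH(OMe)·HCl and iPrMgCl in THF into Weinreb amide F1. Addition of 4-FC6H4MgBr gives 4-fluorophenyl ketone F2. With Cs2CO3 in DMF at high dilution, with heating under argon, the ring D phenoxide displaces the fluoride para to the ketone. This nucleophilic aromatic substitution closes the same 20-membered ring and delivers 18.

**Step 9.** The phenoxide or carbonate may open the 6-unsubstituted pyranone by attack at C6 or at the lactone carbonyl instead of substituting at C4. The alkoxide of the secondary alcohol could also compete to a small extent.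
- Fallback, from 12 back to 15: the pyranone is built on the phenol oxygen instead of being substituted. Phenol 12 is added to methyl buta-2,3-dienoate (K2CO3, MeCN) to give methyl (E)-3-aryloxybut-2-enoate F3. Condensation of its γ-methyl group with Me2NCH(OMe)2 at about 100 °C gives dienamine F4. Treatment with CF3CO2H hydrolyses the enamine and lactonises the resulting enol onto the ester to give 15.

**Step 6.** Reduction may not stop at the aldehyde. The arylacetaldehyde may also be lost by enolisation and aldol reaction during work-up or during the acetylide addition of step 7.
- Fallback, from 10 back to 12: no aldehyde is made. Ester 10 is converted into Weinreb amide F1, the same compound as in the fallback for step 11. HC≡CMgBr adds to give, after acidic quench of the stable chelate, ynone phenol F5. Reduction with NaBH4 and CeCl3·7H2O in MeOH at −78 °C (Luche reduction) gives 12.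

**Step 12.** The benzylic cation may alkylate one of the electron-rich rings across the macrocycle, or the reduction may stall at the alcohol or stilbene stage.
- Fallback, from 18 back to 20: the ketone is removed under basic conditions that generate no cation. Ketone 18 is heated with N2H4·H2O to give hydrazone F6, which is decomposed with KOH in diethylene glycol at about 190 °C (Wolff–Kishner reduction) to 20. Any methyl ether lost under these conditions is of no consequence, since step 13 removes both.

## Further compounds

F1 | step 11 | N-methoxy-N-methyl-2-[3-[4-[2-(3-hydroxy-4-methoxyphenyl)ethyl]-2-methoxyphenoxy]phenyl]acetamide (Weinreb amide) | CON(C)C(=O)Cc1cccc(Oc2ccc(CCc3ccc(OC)c(O)c3)cc2OC)c1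
F2 | step 11 | 1-(4-fluorophenyl)-2-[3-[4-[2-(3-hydroxy-4-methoxyphenyl)ethyl]-2-methoxyphenoxy]phenyl]ethan-1-one | O=C(Cc1cccc(Oc2ccc(CCc3ccc(OC)c(O)c3)cc2OC)c1)c1ccc(F)cc1
F3 | step 9 | methyl (E)-3-[5-[2-[4-[3-(2-hydroxybut-3-yn-1-yl)phenoxy]-3-methoxyphenyl]ethyl]-2-methoxyphenoxy]but-2-enoate (racemic) | COC(=O)/C=C(\C)Oc1cc(CCc2ccc(Oc3cccc(CC(O)C#C)c3)c(OC)c2)ccc1OC
F4 | step 9 | methyl (2E,4E)-5-(dimethylamino)-3-[5-[2-[4-[3-(2-hydroxybut-3-yn-1-yl)phenoxy]-3-methoxyphenyl]ethyl]-2-methoxyphenoxy]penta-2,4-dienoate (racemic) | COC(=O)/C=C(\C=C\N(C)C)Oc1cc(CCc2ccc(Oc3cccc(CC(O)C#C)c3)c(OC)c2)ccc1OC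
F5 | step 6 | 1-[3-[4-[2-(3-hydroxy-4-methoxyphenyl)ethyl]-2-methoxyphenoxy]phenyl]but-3-yn-2-one (ynone phenol) | C#CC(=O)Cc1cccc(Oc2ccc(CCc3ccc(OC)c(O)c3)cc2OC)c1
F6 | step 12 | hydrazone of macrocyclic ketone 18 | COc1cc2ccc1Oc1cccc(c1)CC(=NN)c1ccc(cc1)Oc1cc(ccc1OC)CC2
A1 | alternative 1 | macrocyclic aryl triflate, dimethyl ether | COc1cc2ccc1Oc1cc(OS(=O)(=O)C(F)(F)F)cc(c1)CCc1ccc(cc1)Oc1cc(ccc1OC)CC2
A2 | alternative 1 | open-chain ring A phenol with 2-(trimethylsilyl)-1,3-bis(triflyloxy) ring B | COc1cc(CCc2ccc(OC)c(Oc3ccc(CCc4cc(OS(=O)(=O)C(F)(F)F)c([Si](C)(C)C)c(OS(=O)(=O)C(F)(F)F)c4)cc3)c2)ccc1O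
A3 | alternative 2 | trihalogenated macrocycle, ring A methyl ether | COc1cc2ccc1Oc1cccc(c1)CCc1cc(Cl)c(c(Cl)c1)Oc1cc(cc(Br)c1O)CC2
A4 | alternative 2 | open-chain bis(phenol) with 2,6-dibromophenol ring D and 2,6-dichlorophenol ring C | COc1cc(CCc2cc(Br)c(O)c(Br)c2)ccc1Oc1cccc(CCc2cc(Cl)c(O)c(Cl)c2)c1
A5 | alternative 3 | nitro macrocycle, ring D methyl ether | [O-][N+](=O)c1cc2ccc1Oc1cccc(c1)CCc1ccc(cc1)Oc1cc(ccc1OC)CC2
A6 | alternative 3 | open-chain 4-fluoro-3-nitroaryl ring A with free ring B phenol | O=[N+]([O-])c1cc(CCc2ccc(OC)c(Oc3ccc(CCc4cccc(O)c4)cc3)c2)ccc1F
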